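Numbering used throughout: the carbocycle is C1–C14 (C1 = CH bonded to C15, C2 = O–CH, methyl groups on C4, C8 and C12, acetate on C9); the lactone carbons are C15 (α-carbon), C16 (C=O) and C17 (exocyclic CH2).

## Analysis of the target

The target is a cembranolide: a fourteen-membered carbocycle fused at C1–C2 to an α-methylene-γ-butyrolactone (ring O–C2–C1–C15–C16). The three ring alkenes C3=C4, C7=C8 and C11=C12 are trisubstituted and all E. There are three stereocentres: C1 (R) and C2 (S) are adjacent and carry trans hydrogens, so the lactone is trans-fused. C9 (S) is an isolated allylic carbinol ester, six bonds from C1 and seven from C2 around the ring. The sensitive groups are the exocyclic methylene lactone (a Michael acceptor toward amines, alkoxides, hydrides and radicals), the C2–O bond (allylic to C3=C4), and the C9 allylic acetate, which sits between C7=C8 and C11=C12. The difficulty is to close a fourteen-membered ring without disturbing three trisubstituted E alkenes, and to fix C9 where C1 and C2 are too far away to exert a useful bias. The plan rests on one feature: C9 is a secondary carbinol bonded directly to C8, an sp2 carbon of the C7=C8(Me) alkene. The C8–C9 bond can therefore be made by adding a C8 alkenyl metal to a C9 aldehyde, which closes the ring and creates C9 in one reagent-controlled event.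

## Retrosynthetic reasoning

34 to 33. The acetate O–acyl bond is cut first. An allylic acetate between two alkenes ionises easily and would not survive organometallic steps, whereas the free carbinol 33 is exactly what a carbonyl addition delivers. The forward step only has to acylate a secondary allylic alcohol without allylic transposition.

33 to 31. The ring is opened at C8–C9. This is the only ring bond that joins an sp2 carbon to a carbinol carbon, so it alone can be made by a polar alkenyl-metal addition to an aldehyde. Cutting an sp3–sp3 bond such as C5–C6 or C13–C14 would call for an alkylative macrocyclisation and would create no stereocentre. Closing at one of the trisubstituted alkenes would put E/Z control at risk. The cut at C8–C9 gives seco aldehyde 31, in which the E geometry of C7=C8 is already stored in an alkenyl iodide. The forward reaction must close a fourteen-membered ring at the aldehyde in the presence of the lactone and its conjugated methylene, and must choose one face of the aldehyde under reagent control.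

31 to 30 to 29. No skeletal bond is cut here. Aldehyde 31 is β,γ-unsaturated and prone to conjugation, so it is generated last, from primary alcohol 30, which is carried as silyl ether 29. The forward steps are a mild desilylation and a buffered, non-basic oxidation.

29 to 27 to 15 plus 24. Two bonds at the lactone are cut: C1–C14 and C15=C17. C1 is the β-carbon of the lactone, so the C9–C14 chain of bromide 24 can be added as a copper-modified nucleophile to butenolide 15. The enolate formed is captured with an aminomethyl electrophile to give Mannich base 27, and elimination then gives the exocyclic methylene of 29. This joins two halves of similar size, lets the existing C2 centre set C1 (addition anti to the C2 substituent), and installs C17 in the same operation. The forward reaction must add 1,4 rather than 1,2, stay anti to the C2 alkenyl group and leave the C8 alkenyl iodide alone.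

15 to 14 to 12 plus 13, and 12 to 11. The butenolide C=C bond is cut by ring-closing metathesis logic, leading to acrylate 14, which comes from divinyl carbinol 12 and acryloyl chloride 13. The bond between C2 and the future C1 is then cut, leading to the flat, achiral enal 11. C2 is the centre from which C1 is later derived, so a single catalyst-controlled vinyl addition to 11 is all the absolute stereocontrol the lactone needs.

11 to 10 to 8 to 6 to 4 to 2 to 1. The C8–iodine bond is traced back to methyl alkyne 8 (syn hydrometalation then iodination gives the E iodide 10, and allylic oxidation gives 11). The C8–CH3 bond is traced to terminal alkyne 6, and the C7≡C8 bond to aldehyde 4 by one-carbon homologation. Aldehyde 4 comes from geranyl acetate 1 by cleaving its distal alkene through epoxide 2. This buys the E C3=C4 alkene, the C4 methyl and the C2 oxygen with the starting material.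

24 to 23 to 22 to 21 to 17 plus 18, and 17 to 16. Bromide 24 comes from alcohol 23. The C10–C11 bond is cut to an alkenyl metal and ethylene oxide 18, and the C12–CH3 bond to a syn methylmetalation of alkyne 17, which fixes the E C11=C12 alkene. The two chain oxygens are told apart by a 4-methoxybenzyl ether on C14 (from but-3-yn-1-ol 16) and a silyl ether on C9 (21 to 22 to 23).

## Alternatives that were turned down

Alternative 1: The lactone O–C2 bond is made last, from A2, a fourteen-membered ring in which C15 (a malonic acid carbon) bridges C1 and C2 as a trans-disubstituted cyclopropane. In the forward key step, a trace of acid or Pd(PPh3)4 ionises the C15–C2 bond (donor: the C3=C4 alkene; acceptor: the geminal carboxyl groups), and one carboxylate oxygen recloses on C2 to give α-carboxy lactone A1. Decarboxylative methylenation, desilylation and acetylation would follow.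
- For: the macrocycle could be closed earlier by robust malonate alkylation, and the C1/C2 relationship is stored in the cyclopropane. The exocyclic methylene appears only at the very end. On that point this plan is stronger than the chosen one, where the methylene must survive four steps including the ring closure.
- Against: C2 passes through an allyl cation or π-allyl palladium species spanning C2–C3–C4. Capture at C4 (a seven-membered lactone) and syn/anti equilibration that erodes the E geometry of C3=C4 both become possible. C2 keeps its configuration only if ionisation and capture are both stereospecific. Building a trans cyclopropane inside the large ring is itself a stereochemical problem, and C9 still needs its own step.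
- Comparison: three steps follow the key step instead of one, and two stereochemical questions stay open. The chosen route answers C1/C2 by a well-precedented anti conjugate addition and C9 in the ring closure.

Alternative 2: The ring is cut at C12–C13 (sp2–sp3). In the forward key step, seco lactone A4, which carries a vinyl group on C1 (C14=C13) and an alkenyl iodide at C12, is hydroborated at C13 with a hindered dialkylborane. The alkylborane is then coupled with the iodide under Pd(dppf)Cl2 and aqueous base to give macrocycle A3.
- For: no stereocentre forms in the ring closure, so there is nothing to control, the C11=C12 geometry is carried in, and B-alkyl couplings close large rings dependably. On the ring-closing event itself this is the safer reaction.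
- Against: the exocyclic methylene cannot be present during hydroboration, so A3 still needs enolisation and methylenation on the macrocycle, then desilylation and acetylation. C9 has to be made earlier by a separate intermolecular enantioselective alkenyl addition and then protected. Warm aqueous base is also a hazard for the lactone.
- Comparison: the chosen route offers in its place one step that builds the ring, the C8–C9 bond and C9 together, followed only by an acetylation.

Alternative 3: The ring is cut at C7–C8, taken as an alkyne. In the forward key step, α-methylene lactone A6, whose two arms end in methyl-capped alkynes (one at C7, one at C8 next to the silylated C9 carbinol), is treated with Mo(≡CC6H4OMe-4)(OSiPh3)3 and molecular sieves. A small volatile alkyne is lost and cycloalkyne A5 results.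
- For: alkyne metathesis has no E/Z issue, is very reliable for rings of this size, and tolerates esters and alkenes. C9 is set beforehand by propargylic alcohol chemistry with well-understood enantiocontrol. On both ring closure and C9 control this plan is at least as strong as the chosen one.
- Against: A5 lacks the C8 methyl and the C7=C8 alkene. After desilylation, a hydroxyl-directed trans-hydrometalation must place a metal at C8 regioselectively, and a methyl cross-coupling must follow. All of this happens on a macrocycle carrying a Michael acceptor that is sensitive to metal hydrides and radical conditions, and it adds three or four steps after ring closure.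
- Comparison: the chosen route brings the C8 methyl and the E alkene in from an acyclic, easily purified alkenyl iodide and needs one step after ring closure. It pays for this with a ring closure whose stereochemical outcome depends on the ligand.

Key step: step 19

Remark 1: the facial sense of the amino alcohol in step 7 is assigned by analogy with related additions; the enantiomer named is the one expected to give Re-face attack, and its mirror image would be used if the sense proved opposite. The enantiomer of the oxazoline–sulfonamide ligand in step 19 is chosen so that the 9S carbinol is formed by Re-face attack.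
Remark 2: epoxide 2 and diol 3 are racemic at the former C6 of geranyl acetate; this centre is destroyed in step 2.

## Route

Step 1
Reactants: 1 geranyl acetate [(E)-3,7-dimethylocta-2,6-dien-1-yl acetate]
Product: 2 (E)-5-(3,3-dimethyloxiran-2-yl)-3-methylpent-2-en-1-yl acetate
Conditions: mCPBA (1.05 equiv), NaHCO3, CH2Cl2, 0 °C
Reagents that add atoms: 3-chloroperoxybenzoic acid (mCPBA), OOC(=O)c1cccc(Cl)c1
Why: Prilezhaev epoxidation; the distal trisubstituted alkene is the more electron-rich one because the other is deactivated by the allylic acetate, so mono-epoxidation at the terminus is expected.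

Step 2
Reactants: 2
Product: 4 (E)-3-methyl-6-oxohex-2-en-1-yl acetate, via 6,7-diol acetate 3 (not isolated)
Conditions: H5IO6 (1.2 equiv), THF/H2O, 0 °C
Reagents that add atoms: none
Why: Acid-mediated epoxide opening (water enters at the tertiary carbon) followed by periodate glycol cleavage releases the aldehyde and acetone; the allylic acetate and the E alkene are not touched.

Step 3
Reactants: 4
Product: 6 (E)-3-methylhept-2-en-6-yn-1-ol, via enynyl acetate 5 (not isolated)
Conditions: dimethyl (1-diazo-2-oxopropyl)phosphonate (1.3 equiv), K2CO3 (3 equiv), MeOH, 0 °C → rt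
Reagents that add atoms: dimethyl (1-diazo-2-oxopropyl)phosphonate, CC(=O)C(=[N+]=[N-])P(=O)(OC)OC
Why: Ohira–Bestmann (Seyferth–Gilbert) homologation turns the aldehyde into the terminal alkyne under mild carbonate conditions; the same methanolic K2CO3 transesterifies the allylic acetate, so the free alcohol needed later is released in the same flask.

Step 4
Reactants: 6
Product: 8 (E)-3-methyloct-2-en-6-yn-1-ol, via dilithium alkoxide acetylide 7 (not isolated)
Conditions: n-BuLi (2.1 equiv), THF, −78 → −20 °C; MeI (1.05 equiv), −78 °C → rt
Reagents that add atoms: iodomethane, CI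
Why: Alkylation of a lithium acetylide; in the alkoxide–acetylide dianion the carbon nucleophile is far more reactive toward MeI in THF than the lithium alkoxide, so one equivalent of MeI should methylate carbon only.

Step 5
Reactants: 8
Product: 10 (2E,6E)-7-iodo-3-methylocta-2,6-dien-1-ol, via bis-Zr(Cl)Cp2 alkenyl alkoxide 9 (not isolated)
Conditions: Cp2Zr(H)Cl (3 equiv), THF, 50 °C; then I2, THF, 0 °C
Reagents that add atoms: iodine, II
Why: Hydrozirconation–iodination; Zr–H adds syn, and with excess hydride and warming the regioisomers equilibrate toward zirconium on the less hindered methyl-bearing carbon, after which iodinolysis with retention gives the E iodide. One equivalent of hydride is consumed by the hydroxyl, and the trisubstituted alkene is too hindered to react.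

Step 6
Reactants: 10
Product: 11 (2E,6E)-7-iodo-3-methylocta-2,6-dienal
Conditions: MnO2 (activated, 15 equiv), CH2Cl2, rt
Reagents that add atoms: none
Why: Chemoselective oxidation of an allylic alcohol; the neutral heterogeneous conditions should keep the E enal geometry and leave the alkenyl iodide alone.

Step 7
Reactants: 11
Product: 12 (3R,4E,8E)-9-iodo-5-methyldeca-1,4,8-trien-3-ol
Conditions: CH2=CHMgBr (3 equiv), ZnCl2 (1.5 equiv), THF, 0 °C, then 1,4-dioxane and filtration; 11, (+)-MIB [(2R)-3-exo-morpholinoisoborneol] (10 mol %), toluene, −30 → 0 °C; aq. NH4Cl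
Reagents that add atoms: vinylmagnesium bromide, C=C[Mg]Br (the vinyl group is transferred through divinylzinc made in the flask)
Why: Amino-alcohol-catalysed enantioselective addition of an alkenylzinc reagent to an aldehyde; the chiral zinc aminoalkoxide binds the aldehyde and a second zinc delivers vinyl to the Re face, which sets C2. Zinc reagents add 1,2 to enals and do not touch the alkenyl iodide.

Step 8
Reactants: 12; 13 acryloyl chloride
Product: 14 (3R,4E,8E)-9-iodo-5-methyldeca-1,4,8-trien-3-yl acrylate
Conditions: iPr2NEt (2 equiv), CH2Cl2, −78 → 0 °C
Reagents that add atoms: none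
Why: O-acylation of a secondary alcohol with an acid chloride; low temperature and a hindered amine avoid ionisation of the doubly allylic C–O bond and polymerisation of the acrylate.

Step 9
Reactants: 14
Product: 15 (R)-5-[(1E,5E)-6-iodo-2-methylhepta-1,5-dien-1-yl]furan-2(5H)-one
Conditions: second-generation Grubbs catalyst (5 mol %), CH2Cl2 (5 mM), 40 °C
Reagents that add atoms: none
Why: Ring-closing metathesis of an allyl acrylate to a butenolide; the ruthenium carbene loads on the monosubstituted vinyl group and closes on the acrylate, while the trisubstituted alkene and the trisubstituted alkenyl iodide are too hindered to take part.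

Step 10
Reactants: 16 but-3-yn-1-ol
Product: 17 1-[(but-3-yn-1-yloxy)methyl]-4-methoxybenzene
Conditions: NaH (1.05 equiv), 4-methoxybenzyl chloride, Bu4NI (cat.), THF/DMF, 0 °C → rt
Reagents that add atoms: 4-methoxybenzyl chloride, COc1ccc(CCl)cc1
Why: Williamson etherification; with one equivalent of NaH at 0 °C the alkoxide forms much faster than the acetylide, and the benzyl ether is inert to the organoaluminium chemistry of step 11.

Step 11
Reactants: 17; 18 ethylene oxide
Product: 21 (E)-6-[(4-methoxybenzyl)oxy]-4-methylhex-3-en-1-ol, via alkenyldimethylalane 19 (not isolated), via lithium alkenyl(butyl)dimethylalanate 20 (not isolated)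
Conditions: Me3Al (2 equiv), Cp2ZrCl2 (0.25 equiv), CH2Cl2, 0 °C → rt; volatiles removed; n-BuLi (1 equiv), hexane/THF, −30 °C; ethylene oxide (3 equiv), −30 °C → rt; aq. NH4Cl
Reagents that add atoms: trimethylaluminium, C[Al](C)C
Why: Zirconium-catalysed methylalumination (Negishi carboalumination) adds methyl and aluminium syn, with methyl on the internal carbon; the derived alanate opens the epoxide with retention at the alkenyl carbon, which fixes the E C11=C12 alkene and adds C9–C10.

Step 12
Reactants: 21
Product: 22 (E)-tert-butyl({6-[(4-methoxybenzyl)oxy]-4-methylhex-3-en-1-yl}oxy)dimethylsilane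
Conditions: TBSCl (1.2 equiv), imidazole (2 equiv), DMF, rt
Reagents that add atoms: tert-butyldimethylsilyl chloride, CC(C)(C)[Si](C)(C)Cl
Why: Standard silylation of a primary alcohol; the silyl ether on C9 survives the magnesium and copper chemistry ahead and comes off under mild acid at the end.

Step 13
Reactants: 22
Product: 23 (E)-6-[(tert-butyldimethylsilyl)oxy]-3-methylhex-3-en-1-ol
Conditions: DDQ (1.3 equiv), CH2Cl2/pH 7 buffer (10:1), 0 °C → rt
Reagents that add atoms: none
Why: Oxidative cleavage of the 4-methoxybenzyl ether by benzylic hydride abstraction and hydrolysis of the oxocarbenium ion; the silyl ether and the isolated trisubstituted alkene are inert to DDQ under buffered conditions.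

Step 14
Reactants: 23
Product: 24 (E)-[(6-bromo-4-methylhex-3-en-1-yl)oxy](tert-butyl)dimethylsilane
Conditions: CBr4 (1.3 equiv), PPh3 (1.4 equiv), imidazole, CH2Cl2, 0 °C
Reagents that add atoms: tetrabromomethane, BrC(Br)(Br)Br
Why: Appel bromination of a primary alcohol by SN2 displacement of the alkoxyphosphonium ion; imidazole buffers traces of HBr so that the silyl ether stays on.

Step 15
Reactants: 24; 15
Product: 27 (4R,5R)-4-{(E)-6-[(tert-butyldimethylsilyl)oxy]-3-methylhex-3-en-1-yl}-3-[(dimethylamino)methyl]-5-[(1E,5E)-6-iodo-2-methylhepta-1,5-dien-1-yl]dihydrofuran-2(3H)-one (C3 epimers), via alkylmagnesium bromide 25 (not isolated), via silyl ketene acetal 26 (not isolated)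
Conditions: 24 (1.5 equiv), Mg, THF, rt; then CuBr·SMe2 (0.2 equiv), Me3SiCl (2.5 equiv), 15, THF, −78 °C; then CH2=NMe2+ I− (3 equiv), −78 °C → rt; aq. NaHCO3
Reagents that add atoms: N,N-dimethylmethyleneiminium iodide (Eschenmoser's salt), C=[N+](C)C.[I-]
Why: Copper-catalysed conjugate addition of an alkylmagnesium halide to a butenolide with chlorosilane trapping, then Mannich reaction of the silyl ketene acetal with the iminium salt. The alkylcopper species adds to C1 on the face anti to the C2 alkenyl group, which sets the trans C1/C2 relationship; the C15 centre formed here is removed in step 16. At −78 °C the 1,4-addition should outrun any reaction at the hindered alkenyl iodide.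

Step 16
Reactants: 27
Product: 29 (4R,5S)-4-{(E)-6-[(tert-butyldimethylsilyl)oxy]-3-methylhex-3-en-1-yl}-5-[(1E,5E)-6-iodo-2-methylhepta-1,5-dien-1-yl]-3-methylidenedihydrofuran-2(3H)-one, via trimethylammonium iodide 28 (not isolated)
Conditions: MeI (10 equiv), CH2Cl2, rt; then sat. aq. NaHCO3, rt
Reagents that add atoms: none
Why: Quaternisation of the Mannich base and E1cB elimination of trimethylamine give the exocyclic methylene under very mild base. The change of the C5 descriptor from R to S reflects only a change in substituent priority.

Step 17
Reactants: 29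
Product: 30 (4R,5S)-4-[(E)-6-hydroxy-3-methylhex-3-en-1-yl]-5-[(1E,5E)-6-iodo-2-methylhepta-1,5-dien-1-yl]-3-methylidenedihydrofuran-2(3H)-one
Conditions: aq. HF (48%), MeCN, 0 °C
Reagents that add atoms: none
Why: Acidic fluoride cleavage of a primary silyl ether; no base or nucleophile is present that could add to the methylene lactone, and the conditions are too mild to ionise the allylic C2–O bond.

Step 18
Reactants: 30
Product: 31 (E)-6-{(2S,3R)-2-[(1E,5E)-6-iodo-2-methylhepta-1,5-dien-1-yl]-4-methylidene-5-oxotetrahydrofuran-3-yl}-4-methylhex-3-enal
Conditions: Dess–Martin periodinane (1.3 equiv), NaHCO3, CH2Cl2, 0 °C; used at once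
Reagents that add atoms: none
Why: Dess–Martin oxidation of a homoallylic primary alcohol; the buffered, non-basic conditions are the usual way to reach a β,γ-unsaturated aldehyde without moving the C11=C12 alkene into conjugation.

Step 19
Reactants: 31
Product: 33 (3aR,6E,9S,10E,14E,15aS)-9-hydroxy-6,10,14-trimethyl-3-methylidene-3a,4,5,8,9,12,13,15a-octahydrocyclotetradeca[b]furan-2(3H)-one, via alkenyl-CrCl2 species 32 (not isolated)
Conditions: CrCl2 (4 equiv), the appropriate enantiomer of N-[2-(4-isopropyl-4,5-dihydrooxazol-2-yl)-6-methylphenyl]methanesulfonamide (4.4 equiv), Et3N (4.4 equiv), NiCl2·(2,9-dimethyl-1,10-phenanthroline) (0.2 equiv), LiCl, degassed MeCN/THF, rt; 31 added over 12 h by syringe pump (final 2 mM); aq. work-up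
Reagents that add atoms: none
Why: Zerovalent nickel, formed from NiCl2 and CrCl2, inserts into the C8–iodine bond with retention and hands the alkenyl group to trivalent chromium; the resulting alkenylchromium 32 adds to the C9 aldehyde bound to the same metal, and the chromium alkoxide is hydrolysed on work-up. The closest known reaction type is the nickel/chromium-mediated Nozaki–Hiyama–Kishi coupling of alkenyl iodides with aldehydes, which is established for macrocyclisation and in ligand-controlled asymmetric form. The fourteen-membered ring closes in a 14-exo-trig mode (the carbonyl oxygen stays outside the ring), and slow addition keeps the concentration low enough to favour ring closure over oligomerisation. C9 is set by the chiral oxazoline–sulfonamide ligand on chromium, which shields one face of the coordinated aldehyde so that C8 attacks the Re face to give the S carbinol; C1 and C2 are too remote to help or to interfere. The step needs chemoselectivity for the aldehyde over the lactone carbonyl and the conjugated methylene, which the hard, weakly basic and aldehyde-selective alkenylchromium reagent provides. It needs retention of the E geometry at C7=C8, which follows because insertion and transmetalation both preserve alkene configuration. It also needs the β,γ-unsaturated aldehyde to stay unconjugated, which the absence of free base secures.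

Step 20
Reactants: 33
Product: 34 (3aR,6E,9S,10E,14E,15aS)-6,10,14-trimethyl-3-methylidene-2-oxo-2,3,3a,4,5,8,9,12,13,15a-decahydrocyclotetradeca[b]furan-9-yl acetate (the target; 1R,2S,9S in the C1–C17 numbering)
Conditions: Ac2O (3 equiv), pyridine, DMAP (cat.), CH2Cl2, 0 °C → rt
Reagents that add atoms: acetic anhydride, CC(=O)OC(C)=O
Why: Acylation of a secondary allylic alcohol at oxygen; the C9–O bond is not broken, so the configuration is retained and no allylic transposition can occur.

## Compound list

1 | geranyl acetate | CC(C)=CCC/C(C)=C/COC(C)=O | starting material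
2 | (E)-5-(3,3-dimethyloxiran-2-yl)-3-methylpent-2-en-1-yl acetate (racemic epoxide) | CC(=O)OC/C=C(\C)CCC1OC1(C)C | intermediate
3 | (E)-6,7-dihydroxy-3,7-dimethyloct-2-en-1-yl acetate (racemic, not isolated) | CC(=O)OC/C=C(\C)CCC(O)C(C)(C)O | intermediate
4 | (E)-3-methyl-6-oxohex-2-en-1-yl acetate | CC(=O)OC/C=C(\C)CCC=O | intermediate
5 | (E)-3-methylhept-2-en-6-yn-1-yl acetate (not isolated) | CC(=O)OC/C=C(\C)CCC#C | intermediate
6 | (E)-3-methylhept-2-en-6-yn-1-ol | OC/C=C(\C)CCC#C | intermediate
7 | dilithium alkoxide acetylide of 6 (not isolated) | [Li]OC/C=C(\C)CCC#C[Li] | intermediate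
8 | (E)-3-methyloct-2-en-6-yn-1-ol | OC/C=C(\C)CCC#CC | intermediate
9 | (2E,6E)-7-[Zr(Cl)Cp2]-3-methylocta-2,6-dien-1-yl O–Zr(Cl)Cp2 alkoxide (not isolated) | Cl[Zr](OC/C=C(\C)CC/C=C(\C)[Zr](Cl)(C1C=CC=C1)C1C=CC=C1)(C1C=CC=C1)C1C=CC=C1 | intermediate
10 | (2E,6E)-7-iodo-3-methylocta-2,6-dien-1-ol | OC/C=C(\C)CC/C=C(\C)I | intermediate
11 | (2E,6E)-7-iodo-3-methylocta-2,6-dienal | O=C/C=C(\C)CC/C=C(\C)I | intermediate
12 | (3R,4E,8E)-9-iodo-5-methyldeca-1,4,8-trien-3-ol | C=C[C@@H](O)/C=C(\C)CC/C=C(\C)I | intermediate
13 | acryloyl chloride | C=CC(=O)Cl | starting material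
14 | (3R,4E,8E)-9-iodo-5-methyldeca-1,4,8-trien-3-yl acrylate | C=CC(=O)O[C@H](C=C)/C=C(\C)CC/C=C(\C)I | intermediate
15 | (R)-5-[(1E,5E)-6-iodo-2-methylhepta-1,5-dien-1-yl]furan-2(5H)-one | O=C1C=C[C@H](/C=C(\C)CC/C=C(\C)I)O1 | intermediate
16 | but-3-yn-1-ol | C#CCCO | starting material
17 | 1-[(but-3-yn-1-yloxy)methyl]-4-methoxybenzene | C#CCCOCc1ccc(OC)cc1 | intermediate
18 | ethylene oxide | C1CO1 | starting material
19 | (E)-{4-[(4-methoxybenzyl)oxy]-2-methylbut-1-en-1-yl}dimethylaluminium (not isolated) | C[Al](C)/C=C(\C)CCOCc1ccc(OC)cc1 | intermediate
20 | lithium butyl{(E)-4-[(4-methoxybenzyl)oxy]-2-methylbut-1-en-1-yl}dimethylaluminate (not isolated) | [Li+].CCCC[Al-](C)(C)/C=C(\C)CCOCc1ccc(OC)cc1 | intermediate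
21 | (E)-6-[(4-methoxybenzyl)oxy]-4-methylhex-3-en-1-ol | OCC/C=C(\C)CCOCc1ccc(OC)cc1 | intermediate
22 | (E)-tert-butyl({6-[(4-methoxybenzyl)oxy]-4-methylhex-3-en-1-yl}oxy)dimethylsilane | CC(C)(C)[Si](C)(C)OCC/C=C(\C)CCOCc1ccc(OC)cc1 | intermediate
23 | (E)-6-[(tert-butyldimethylsilyl)oxy]-3-methylhex-3-en-1-ol | OCC/C(C)=C/CCO[Si](C)(C)C(C)(C)C | intermediate
24 | (E)-[(6-bromo-4-methylhex-3-en-1-yl)oxy](tert-butyl)dimethylsilane | BrCC/C(C)=C/CCO[Si](C)(C)C(C)(C)C | intermediate
25 | {(E)-6-[(tert-butyldimethylsilyl)oxy]-3-methylhex-3-en-1-yl}magnesium bromide (not isolated) | Br[Mg]CC/C(C)=C/CCO[Si](C)(C)C(C)(C)C | intermediate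
26 | tert-butyl{[(E)-6-{(2R,3R)-2-[(1E,5E)-6-iodo-2-methylhepta-1,5-dien-1-yl]-5-[(trimethylsilyl)oxy]-2,3-dihydrofuran-3-yl}-4-methylhex-3-en-1-yl]oxy}dimethylsilane (silyl ketene acetal, not isolated) | C[Si](C)(C)OC1=C[C@@H](CC/C(C)=C/CCO[Si](C)(C)C(C)(C)C)[C@H](/C=C(\C)CC/C=C(\C)I)O1 | intermediate
27 | (4R,5R)-4-{(E)-6-[(tert-butyldimethylsilyl)oxy]-3-methylhex-3-en-1-yl}-3-[(dimethylamino)methyl]-5-[(1E,5E)-6-iodo-2-methylhepta-1,5-dien-1-yl]dihydrofuran-2(3H)-one (C3 epimers, mainly 3,4-trans) | CN(C)CC1C(=O)O[C@@H](/C=C(\C)CC/C=C(\C)I)[C@@H]1CC/C(C)=C/CCO[Si](C)(C)C(C)(C)C | intermediate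
28 | trimethylammonium iodide of 27 (not isolated) | C[N+](C)(C)CC1C(=O)O[C@@H](/C=C(\C)CC/C=C(\C)I)[C@@H]1CC/C(C)=C/CCO[Si](C)(C)C(C)(C)C.[I-] | intermediate
29 | (4R,5S)-4-{(E)-6-[(tert-butyldimethylsilyl)oxy]-3-methylhex-3-en-1-yl}-5-[(1E,5E)-6-iodo-2-methylhepta-1,5-dien-1-yl]-3-methylidenedihydrofuran-2(3H)-one | C=C1C(=O)O[C@@H](/C=C(\C)CC/C=C(\C)I)[C@@H]1CC/C(C)=C/CCO[Si](C)(C)C(C)(C)C | intermediate
30 | (4R,5S)-4-[(E)-6-hydroxy-3-methylhex-3-en-1-yl]-5-[(1E,5E)-6-iodo-2-methylhepta-1,5-dien-1-yl]-3-methylidenedihydrofuran-2(3H)-one | C=C1C(=O)O[C@@H](/C=C(\C)CC/C=C(\C)I)[C@@H]1CC/C(C)=C/CCO | intermediate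
31 | (E)-6-{(2S,3R)-2-[(1E,5E)-6-iodo-2-methylhepta-1,5-dien-1-yl]-4-methylidene-5-oxotetrahydrofuran-3-yl}-4-methylhex-3-enal | C=C1C(=O)O[C@@H](/C=C(\C)CC/C=C(\C)I)[C@@H]1CC/C(C)=C/CC=O | intermediate
32 | C8 alkenyl-CrCl2 species of 31 (trivalent chromium, ligand omitted; not isolated) | C=C1C(=O)O[C@@H](/C=C(\C)CC/C=C(\C)[Cr](Cl)Cl)[C@@H]1CC/C(C)=C/CC=O | intermediate
33 | (3aR,6E,9S,10E,14E,15aS)-9-hydroxy-6,10,14-trimethyl-3-methylidene-3a,4,5,8,9,12,13,15a-octahydrocyclotetradeca[b]furan-2(3H)-one | C=C1C(=O)O[C@H]2/C=C(\C)CC/C=C(\C)[C@@H](O)C/C=C(\C)CC[C@H]12 | intermediate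
34 | (3aR,6E,9S,10E,14E,15aS)-6,10,14-trimethyl-3-methylidene-2-oxo-2,3,3a,4,5,8,9,12,13,15a-decahydrocyclotetradeca[b]furan-9-yl acetate | C=C1C(=O)O[C@H]2/C=C(\C)CC/C=C(\C)[C@@H](OC(C)=O)C/C=C(\C)CC[C@H]12 | target

## Step count and least certain steps

Total: 20 steps (steps 1–9 to butenolide 15, steps 10–14 to bromide 24, steps 15–20 for union, ring closure and acetylation). Longest linear sequence: 15 steps (steps 1–9 and 15–20, from geranyl acetate).

Step 19 (key step). The most likely failure is poor facial selectivity at C9. The ligand-bound chromium has to distinguish the aldehyde faces inside a macrocyclic transition state whose own conformational preferences may dilute or oppose the ligand. Intermolecular coupling competes if the dilution is not held, and too much NiCl2 promotes homocoupling of the alkenyl iodide. Fallback, setting out from 31: the ring is closed without stereocontrol (CrCl2, catalytic NiCl2, DMSO/THF, slow addition), which should give 33 together with its C9 epimer, the (9R)-alcohol F1. The mixture is oxidised with Dess–Martin periodinane and NaHCO3 to the macrocyclic C9 enone F2. F2 is then reduced with (R)-2-methyl-CBS-oxazaborolidine and catecholborane at −78 °C (Corey–Bakshi–Shibata reduction). The C8 alkenyl group acts as the large substituent and the C10 methylene as the small one, so the 9S alcohol is expected, and the route is rejoined at 33.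

Step 15. Several processes can compete with the wanted 1,4-addition and capture. These are deprotonation at the doubly activated C–H next to the ring oxygen of 15 (loss of enantiopurity), allylic substitution at that carbon, reaction of the alkylcopper species at the alkenyl iodide, and incomplete capture of the silyl ketene acetal by the iminium salt in the presence of magnesium salts. Fallback, setting out from 15 and 25 (made from 24): the copper-catalysed addition is run as before but quenched with aqueous NH4Cl, giving the trans lactone F3, which can be purified. Deprotonation with LiN(SiMe3)2 at −78 °C and aldol reaction with monomeric formaldehyde give the hydroxymethyl lactone F4. Mesylation (MsCl, Et3N) to the mesylate F5 and elimination with DBU rejoin the route at 29. This replaces the Mannich capture with an aldol–dehydration sequence that does not depend on the state of the enolate after the conjugate addition.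

Step 7. The most likely failure is insufficient enantioselectivity. A background addition promoted by residual magnesium halide can compete, and a β,β-disubstituted enal offers the catalyst only a modest steric difference. Fallback, setting out from 11: vinylmagnesium bromide in THF at −78 °C gives the racemic alcohol F6. Kinetic resolution with immobilised lipase B from Candida antarctica (Novozym 435) and vinyl acetate in hexane should acylate the R enantiomer, in line with the empirical rule for lipases (large alkenyl group against small vinyl group). This gives the (R)-acetate F7 and leaves the (S)-alcohol F8, which is separated. Methanolysis of F7 (K2CO3, MeOH) rejoins the route at 12.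

Step 5. The most likely failure is incomplete regiocontrol of the Zr–H addition across the internal alkyne, so that iodine also ends up on C7; the two alkyne carbons differ only as methyl against methylene. Fallback, setting out from 6 and replacing steps 4 and 5: double deprotonation (n-BuLi) and silylation with Me3SiCl give the bis-silyl compound F9. Mild acidic methanolysis frees the hydroxyl to give the C-silyl alkynol F10. Hydroalumination with i-Bu2AlH in heptane at 50 °C places aluminium on the silyl-bearing carbon with net trans addition. Conversion to the alanate with MeLi and methylation with MeI then give the (E)-vinylsilane F11. Iododesilylation with N-iodosuccinimide in MeCN/ClCH2CN at 0 °C proceeds with retention and rejoins the route at 10. Here the regiochemistry is dictated by silicon and not by a small steric difference.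

## Further compounds

F1 | step 19 | (3aR,6E,9R,10E,14E,15aS)-9-hydroxy-6,10,14-trimethyl-3-methylidene-3a,4,5,8,9,12,13,15a-octahydrocyclotetradeca[b]furan-2(3H)-one (C9 epimer of 33) | C=C1C(=O)O[C@H]2/C=C(\C)CC/C=C(\C)[C@H](O)C/C=C(\C)CC[C@H]12
F2 | step 19 | (3aR,6E,10E,14E,15aS)-6,10,14-trimethyl-3-methylidene-3a,4,5,12,13,15a-hexahydrocyclotetradeca[b]furan-2,9(3H,8H)-dione (macrocyclic C9 enone) | C=C1C(=O)O[C@H]2/C=C(\C)CC/C=C(\C)C(=O)C/C=C(\C)CC[C@H]12
F3 | step 15 | (4R,5R)-4-{(E)-6-[(tert-butyldimethylsilyl)oxy]-3-methylhex-3-en-1-yl}-5-[(1E,5E)-6-iodo-2-methylhepta-1,5-dien-1-yl]dihydrofuran-2(3H)-one | O=C1C[C@@H](CC/C(C)=C/CCO[Si](C)(C)C(C)(C)C)[C@H](/C=C(\C)CC/C=C(\C)I)O1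
F4 | step 15 | (4R,5R)-4-{(E)-6-[(tert-butyldimethylsilyl)oxy]-3-methylhex-3-en-1-yl}-3-(hydroxymethyl)-5-[(1E,5E)-6-iodo-2-methylhepta-1,5-dien-1-yl]dihydrofuran-2(3H)-one (C3 epimers) | OCC1C(=O)O[C@@H](/C=C(\C)CC/C=C(\C)I)[C@@H]1CC/C(C)=C/CCO[Si](C)(C)C(C)(C)C
F5 | step 15 | methanesulfonate of F4 | CS(=O)(=O)OCC1C(=O)O[C@@H](/C=C(\C)CC/C=C(\C)I)[C@@H]1CC/C(C)=C/CCO[Si](C)(C)C(C)(C)C
F6 | step 7 | racemic (4E,8E)-9-iodo-5-methyldeca-1,4,8-trien-3-ol | C=CC(O)/C=C(\C)CC/C=C(\C)I
F7 | step 7 | (3R,4E,8E)-9-iodo-5-methyldeca-1,4,8-trien-3-yl acetate | CC(=O)O[C@H](C=C)/C=C(\C)CC/C=C(\C)I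
F8 | step 7 | (3S,4E,8E)-9-iodo-5-methyldeca-1,4,8-trien-3-ol | C=C[C@H](O)/C=C(\C)CC/C=C(\C)I
F9 | step 5 | (E)-trimethyl{[3-methyl-7-(trimethylsilyl)hept-2-en-6-yn-1-yl]oxy}silane | C[Si](C)(C)OC/C=C(\C)CCC#C[Si](C)(C)C
F10 | step 5 | (E)-3-methyl-7-(trimethylsilyl)hept-2-en-6-yn-1-ol | OC/C=C(\C)CCC#C[Si](C)(C)C
F11 | step 5 | (2E,6E)-3-methyl-7-(trimethylsilyl)octa-2,6-dien-1-ol | OC/C=C(\C)CC/C=C(\C)[Si](C)(C)C
A1 | alternative 1 | macrocyclic trans α-carboxy-γ-lactone, C9 tert-butyldimethylsilyl ether | OC(=O)[C@H]1C(=O)O[C@H]2/C=C(\C)CC/C=C(\C)[C@@H](O[Si](C)(C)C(C)(C)C)C/C=C(\C)CC[C@H]12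
A2 | alternative 1 | macrocyclic trans-2-alkenylcyclopropane-1,1-dicarboxylic acid (C15 bridging C1 and C2), C9 tert-butyldimethylsilyl ether | OC(=O)C1(C(O)=O)[C@H]2/C=C(\C)CC/C=C(\C)[C@@H](O[Si](C)(C)C(C)(C)C)C/C=C(\C)CC[C@H]12
A3 | alternative 2 | fourteen-membered carbocycle fused to the saturated lactone (C15 = CH2), C9 tert-butyldimethylsilyl ether | O=C1O[C@H]2/C=C(\C)CC/C=C(\C)[C@@H](O[Si](C)(C)C(C)(C)C)C/C=C(\C)CC[C@@H]2C1
A4 | alternative 2 | seco trans lactone with a vinyl group on C1 and the (E)-alkenyl iodide at C12, C9 tert-butyldimethylsilyl ether | O=C1C[C@@H](C=C)[C@H](/C=C(\C)CC/C=C(\C)[C@@H](O[Si](C)(C)C(C)(C)C)C/C=C(\C)I)O1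
A5 | alternative 3 | fourteen-membered C7≡C8 cycloalkyne fused to the α-methylene lactone, C9 tert-butyldimethylsilyl ether | C=C1C(=O)O[C@H]2/C=C(\C)CCC#C[C@@H](O[Si](C)(C)C(C)(C)C)C/C=C(\C)CC[C@H]12
A6 | alternative 3 | trans α-methylene lactone with two methyl-capped alkyne arms (at C7 and C8), C9 tert-butyldimethylsilyl ether | C=C1C(=O)O[C@@H](/C=C(\C)CCC#CC)[C@@H]1CC/C(C)=C/C[C@H](O[Si](C)(C)C(C)(C)C)C#CC
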